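The numbers come from no measurement.

The hour of full catalyst is the unit of this reckoning: one hour in which the whole charge of Z works at 60 °C.

| setting | ash | oak | birch | larch |
|---|---|---|---|---|
| J | 0.065 M | 0.065 M | 0.065 M | 0.065 M |
| Q | 0.600 equiv | 0.600 equiv | 0.600 equiv | 0.600 equiv |
| Z | 9.8 mol% | 9.8 mol% | 9.8 mol% | 9.8 mol% |
| temperature | 60 °C | 45 °C | 30 °C |  |
| time | 2.5 h | 2.5 h | 2.5 h | 2.5 h |
| remark |  |  |  | at 60 °C until 30 min, from then on at 30 °C |

    Z ⇌ L (K1 = 9.3, k1 = 3.3 h⁻¹, Ea1 = 107 kJ mol⁻¹, ΔH1 = −90.0 kJ mol⁻¹)
    J + Q + Z ⇌ J.Q + Z, rate k2*[J]*[Q]*[Z] forward; the back reaction follows from the equilibrium constant (K2 = 230 M⁻¹, k2 = 4900 M⁻² h⁻¹, Ea2 = 43.0 kJ mol⁻¹, ΔH2 = −15.0 kJ mol⁻¹)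
    (constants at 60 °C)

- all constants are for 60 °C and move with temperature by the activation energies and enthalpies

1. the best flask by amount of J.Q, in percent of the J charged; "all alike" if 1.5 percentage points covers them all (ash / oak / birch / larch / all alike)
2. amount of J.Q at the end, in percent of the J charged, ash
3. amount of J.Q at the end, in percent of the J charged, oak
4. amount of J.Q at the end, in percent of the J charged, birch
5. amount of J.Q at the end, in percent of the J charged, larch

Q is the limiting reagent in each flask, so at 0.600 equiv the yield of J.Q is capped at that fraction of the J charged. With the back reaction struck out and H hours of full catalyst, the rate law integrates to a closed form, where q is the equivalents of Q: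

m = 4900 M⁻² h⁻¹ × Z charged × (J charged − Q charged) = 0.812 h⁻¹

G = exp(m × H), yield = q(G − 1)/(G − q)

In ash, Z and L relax towards each other with time constant 0.274 h, shorter than the run of 2.5 h. Taking that fast step as settled leaves a free share of Z of 9.71%, which gives:

H = free share × time = 0.243 h, yield 21.1%

The weak link is the start, since the charge begins as whole Z. The excess over the free share decays with that time constant and adds its own hours:

tail = 0.247 h, about as much as the settled part

H = 0.490 h, yield 33.0%

These working hours are the time integral of the free share of Z, weighted by the speed of step two relative to 60 °C. At that yield in ash the back rate stands at 12.2% of the forward rate, which this reckoning leaves struck out.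

Birch, with Z counted whole, has its speed divided by 4.6:

H = 0.538 h, yield 34.7%

Oak lies about midway, so its equilibrium constant and speed factor are taken as geometric means. Its relaxation half-life of 1.27 h gives a time constant of 1.83 h, and the free share towards which its Z relaxes is 2.11%:

H = 0.643 h, yield 37.9%

Oak holds more working hours than ash or birch, so this reckoning commits to oak.

The forecast also names oak, with 32.1% for ash, 37.5% for oak, 32.5% for birch and 26.7% for larch, the first three below the 33.0%, 37.9% and 34.7% reckoned here, and it holds that “the catalyst's loss to L is the main limit”.

The simulation gives 32.1% for ash, 37.5% for oak, 32.5% for birch and 26.8% for larch, with oak ahead.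

Ash, credited with 0.490 h, ended with Z at 9.72% of its charge. In larch, J.Q reached 21.6% by 0.500 h while Z fell to 24.2%; after the change to 30 °C, Z eased to 21.0% by 2.50 h while J.Q went on rising. The hot stretch of larch holds 0.256 h of working hours, and the cold stretch, with Z taken as the mean of those two values and the speed divided by 4.6, holds 0.0974 h. Together they are worth 27.2% of J.Q, and larch holds 26.8% at 2.50 h.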